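The furan ring (O1, C2–C5) is disconnected at the O1–C2 bond. Read backwards, O1–C5 is a CH2OH group and C5–C4–C1' is the chain of a 2,3-epoxy alcohol whose oxirane spans C4 and the side-chain carbinol carbon C1'; the quaternary oxirane carbon (future C4) bears the arylethynyl unit that becomes C3 and C2. One gold-catalysed cycloisomerisation closes the ring by 5-endo-dig attack of the hydroxyl and aromatises it by opening the oxirane at C4, which frees the C1' hydroxyl with its configuration untouched. The precursor is the (2S,3S)-2-arylethynyl-3-prenyl epoxy alcohol from a Sharpless epoxidation, with the hydroquinone masked as its bis-silyl ether.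

Key step: step 9

Remark: furan numbering is O1, C2 (aryl), C3, C4 (side chain), C5, and C1' is the carbinol carbon; the face rule of the Sharpless epoxidation known for simple (E)-allylic alcohols is assumed to hold for the 2-alkynyl allylic alcohol 11.

Step 1
Reactants: 1 propargyl alcohol (prop-2-yn-1-ol); 2 prenyl bromide (1-bromo-3-methylbut-2-ene)
Product: 3 6-methylhept-5-en-2-yn-1-ol
Conditions: CuI (10 mol %), n-Bu4NBr (10 mol %), K2CO3, DMF, rt
Reagents that add atoms: none
Why: Copper-catalysed allylation of a terminal alkyne, in which the copper acetylide should attack the unhindered primary carbon of the allylic bromide to give the linear 1,4-enyne, the free hydroxyl being tolerated under carbonate.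

Step 2
Reactants: 3 6-methylhept-5-en-2-yn-1-ol
Product: 4 (Z)-6-methyl-2-(tributylstannyl)hepta-2,5-dien-1-ol
Conditions: Bu3SnH (1.1 equiv, slow addition), [Cp*RuCl]4 (1.25 mol %), CH2Cl2, rt
Reagents that add atoms: tributyltin hydride, CCCC[SnH](CCCC)CCCC
Why: Ruthenium-catalysed trans-hydrostannation of a propargylic alcohol, in which hydrogen bonding of the hydroxyl to the chloride ligand should steer tin to the proximal alkyne carbon and H and Sn add anti, giving the (Z)-α-stannyl allylic alcohol while the remote trisubstituted alkene stays out of the reaction.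

Step 3
Reactants: 4 (Z)-6-methyl-2-(tributylstannyl)hepta-2,5-dien-1-ol
Product: 5 (Z)-2-iodo-6-methylhepta-2,5-dien-1-ol
Conditions: I2 (1.05 equiv), CH2Cl2, 0 °C
Reagents that add atoms: iodine, II
Why: Iododestannylation is an ipso substitution with retention of alkene geometry and should be far faster than any addition of iodine to the prenyl alkene.

Step 4
Reactants: 6 2,5-dihydroxybenzaldehyde
Product: 7 2,5-bis(tert-butyldimethylsilyloxy)benzaldehyde
Conditions: TBSCl (2.4 equiv), imidazole (5 equiv), DMF, rt
Reagents that add atoms: tert-butyldimethylsilyl chloride, CC(C)(C)[Si](C)(C)Cl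
Why: Standard silylation of phenols with silyl chloride and imidazole, which in DMF should also reach the hydrogen-bonded ortho hydroxyl.

Step 5
Reactants: 7 2,5-bis(tert-butyldimethylsilyloxy)benzaldehyde
Product: 8 2-(2,2-dibromovinyl)-1,4-bis(tert-butyldimethylsilyloxy)benzene
Conditions: CBr4, PPh3, Zn dust (2 equiv each), CH2Cl2, rt; then 7, 0 °C to rt
Reagents that add atoms: carbon tetrabromide, BrC(Br)(Br)Br
Why: First stage of the Corey–Fuchs alkyne synthesis (Wittig reaction of Ph3P=CBr2), chosen over a Seyferth–Gilbert type homologation because it needs neither carbonate in methanol nor a long-lived alkoxide, both of which endanger aryl silyl ethers next to a formyl group.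

Step 6
Reactants: 8 2-(2,2-dibromovinyl)-1,4-bis(tert-butyldimethylsilyloxy)benzene
Product: 10 2-ethynyl-1,4-bis(tert-butyldimethylsilyloxy)benzene, via lithium acetylide 9 (not isolated)
Conditions: n-BuLi (2.1 equiv), THF, −78 °C; then sat. aq. NH4Cl
Reagents that add atoms: none
Why: Second stage of the Corey–Fuchs synthesis, in which bromine–lithium exchange, Fritsch–Buttenberg–Wiechell rearrangement and deprotonation give the lithium acetylide that is protonated on work-up, while at −78 °C butyllithium should not attack the silyl ethers.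

Step 7
Reactants: 5 (Z)-2-iodo-6-methylhepta-2,5-dien-1-ol; 10 2-ethynyl-1,4-bis(tert-butyldimethylsilyloxy)benzene
Product: 11 (E)-2-{[2,5-bis(tert-butyldimethylsilyloxy)phenyl]ethynyl}-6-methylhepta-2,5-dien-1-ol
Conditions: Pd(PPh3)2Cl2 (3 mol %), CuI (5 mol %), Et3N, THF, rt, degassed
Reagents that add atoms: none
Why: Sonogashira coupling of a vinyl iodide with a terminal aryl alkyne proceeds at room temperature with retention of alkene geometry and tolerates the free allylic hydroxyl and the aryl silyl ethers.

Step 8
Reactants: 11 (E)-2-{[2,5-bis(tert-butyldimethylsilyloxy)phenyl]ethynyl}-6-methylhepta-2,5-dien-1-ol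
Product: 12 (2S,3S)-{2-{[2,5-bis(tert-butyldimethylsilyloxy)phenyl]ethynyl}-3-(3-methylbut-2-enyl)oxiran-2-yl}methanol
Conditions: Ti(O-i-Pr)4 (10 mol %), L-(+)-DET (12 mol %), t-BuOOH (2 equiv, in decane), 4 Å MS, CH2Cl2, −20 °C
Reagents that add atoms: tert-butyl hydroperoxide, CC(C)(C)OO
Why: Sharpless asymmetric epoxidation, in which titanium binds the allylic hydroxyl so that only the allylic alkene is oxidised (prenyl alkene and alkyne untouched) and the L-(+)-tartrate ligand delivers oxygen to the face that turns an (E)-allylic alcohol into the (2S,3S)-oxirane, which sets C3, the later C1'.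

Step 9
Reactants: 12 (2S,3S)-{2-{[2,5-bis(tert-butyldimethylsilyloxy)phenyl]ethynyl}-3-(3-methylbut-2-enyl)oxiran-2-yl}methanol
Product: 14 (S)-1-{5-[2,5-bis(tert-butyldimethylsilyloxy)phenyl]furan-3-yl}-4-methylpent-3-en-1-ol, via spiro-epoxy dihydrofuran 13 (not isolated)
Conditions: Ph3PAuNTf2 (2 mol %), THF, 0 °C to rt; then Et3N
Reagents that add atoms: none
Why: Proposed new method: Ph3PAu+ (monovalent gold) coordinates the aryl alkyne, whose electron-rich aryl group makes the aryl-bearing carbon the electrophilic end, and the primary hydroxyl adds anti to gold in a 5-endo-dig closure that forms the O1–C2 bond and the furan ring; protodeauration gives 13, a 4,5-dihydrofuran with a spiro-oxirane at C4. The enol ether of 13 then pushes out the C4–O bond of the oxirane, and loss of a C5 proton from the resulting oxocarbenium ion aromatises the ring and leaves the oxirane oxygen as the C1' hydroxyl. The closest known reaction types are the gold- or silver-catalysed cyclodehydration of 3-alkyne-1,2-diols to furans and the cycloisomerisation of alkynyl oxiranes to furans; here the oxirane oxygen takes the place of the departing hydroxyl, so the reaction is an isomerisation. No stereocentre is formed: C1' was set in step 8 and keeps its (S) configuration because its C–O bond is never broken, whereas the second oxirane carbon becomes sp2 (C4). The step needs chemoselectivity for the hydroxyl over the oxirane oxygen, the ortho-silyloxy oxygen and the prenyl alkene (a 1,6-enyne partner); the free, unhindered hydroxyl three atoms from the alkyne reaches C2 without strain, whereas the oxirane oxygen would have to pass through a strained bicyclic oxonium ion, the silyl ether oxygen is hindered and weakly nucleophilic, and the oxirane also keeps the C1' oxygen from competing as a second hydroxyl. A low catalyst loading in THF at 0 °C and an amine quench should keep the acid-sensitive furyl carbinol from ionising.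

Step 10
Reactants: 14 (S)-1-{5-[2,5-bis(tert-butyldimethylsilyloxy)phenyl]furan-3-yl}-4-methylpent-3-en-1-ol; 15 3-methylbut-2-enoic acid
Product: 16 (S)-1-{5-[2,5-bis(tert-butyldimethylsilyloxy)phenyl]furan-3-yl}-4-methylpent-3-en-1-yl 3-methylbut-2-enoate
Conditions: DCC (1.3 equiv), DMAP (10 mol %), CH2Cl2, 0 °C to rt
Reagents that add atoms: none
Why: Steglich esterification acylates the secondary alcohol at oxygen only, so C1' keeps its configuration, and a catalytic amount of DMAP at low temperature should limit migration of the enoate double bond.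

Step 11
Reactants: 16 (S)-1-{5-[2,5-bis(tert-butyldimethylsilyloxy)phenyl]furan-3-yl}-4-methylpent-3-en-1-yl 3-methylbut-2-enoate
Product: 17 (S)-1-[5-(2,5-dihydroxyphenyl)furan-3-yl]-4-methylpent-3-en-1-yl 3-methylbut-2-enoate (target)
Conditions: TBAF (2.4 equiv), AcOH (2.4 equiv), THF, 0 °C, argon
Reagents that add atoms: none
Why: Fluoride cleaves aryl silyl ethers fast, and acetic acid protonates the phenoxides at once, so that the furylic ester and the enoate should not see free base, while exclusion of air guards the hydroquinone against oxidation.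

Compound list
1 | propargyl alcohol (prop-2-yn-1-ol) | C#CCO | starting material
2 | prenyl bromide (1-bromo-3-methylbut-2-ene) | CC(C)=CCBr | starting material
3 | 6-methylhept-5-en-2-yn-1-ol | CC(C)=CCC#CCO | intermediate
4 | (Z)-6-methyl-2-(tributylstannyl)hepta-2,5-dien-1-ol | OC/C(=C/CC=C(C)C)[Sn](CCCC)(CCCC)CCCC | intermediate
5 | (Z)-2-iodo-6-methylhepta-2,5-dien-1-ol | OC/C(I)=C/CC=C(C)C | intermediate
6 | 2,5-dihydroxybenzaldehyde | O=Cc1cc(O)ccc1O | starting material
7 | 2,5-bis(tert-butyldimethylsilyloxy)benzaldehyde | O=Cc1cc(O[Si](C)(C)C(C)(C)C)ccc1O[Si](C)(C)C(C)(C)C | intermediate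
8 | 2-(2,2-dibromovinyl)-1,4-bis(tert-butyldimethylsilyloxy)benzene | BrC(Br)=Cc1cc(O[Si](C)(C)C(C)(C)C)ccc1O[Si](C)(C)C(C)(C)C | intermediate
9 | lithium [2,5-bis(tert-butyldimethylsilyloxy)phenyl]acetylide (formed in the flask, not isolated) | [Li]C#Cc1cc(O[Si](C)(C)C(C)(C)C)ccc1O[Si](C)(C)C(C)(C)C | intermediate
10 | 2-ethynyl-1,4-bis(tert-butyldimethylsilyloxy)benzene | C#Cc1cc(O[Si](C)(C)C(C)(C)C)ccc1O[Si](C)(C)C(C)(C)C | intermediate
11 | (E)-2-{[2,5-bis(tert-butyldimethylsilyloxy)phenyl]ethynyl}-6-methylhepta-2,5-dien-1-ol | OC/C(C#Cc1cc(O[Si](C)(C)C(C)(C)C)ccc1O[Si](C)(C)C(C)(C)C)=C/CC=C(C)C | intermediate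
12 | (2S,3S)-{2-{[2,5-bis(tert-butyldimethylsilyloxy)phenyl]ethynyl}-3-(3-methylbut-2-enyl)oxiran-2-yl}methanol | OC[C@]1(C#Cc2cc(O[Si](C)(C)C(C)(C)C)ccc2O[Si](C)(C)C(C)(C)C)O[C@H]1CC=C(C)C | intermediate
13 | (2S,3S)-6-[2,5-bis(tert-butyldimethylsilyloxy)phenyl]-2-(3-methylbut-2-enyl)-1,5-dioxaspiro[2.4]hept-6-ene (formed in the flask, not isolated) | O1C[C@]2(C=C1c3cc(O[Si](C)(C)C(C)(C)C)ccc3O[Si](C)(C)C(C)(C)C)O[C@H]2CC=C(C)C | intermediate
14 | (S)-1-{5-[2,5-bis(tert-butyldimethylsilyloxy)phenyl]furan-3-yl}-4-methylpent-3-en-1-ol | CC(C)=CC[C@H](O)c1coc(-c2cc(O[Si](C)(C)C(C)(C)C)ccc2O[Si](C)(C)C(C)(C)C)c1 | intermediate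
15 | 3-methylbut-2-enoic acid | CC(C)=CC(=O)O | starting material
16 | (S)-1-{5-[2,5-bis(tert-butyldimethylsilyloxy)phenyl]furan-3-yl}-4-methylpent-3-en-1-yl 3-methylbut-2-enoate | CC(C)=CC[C@H](OC(=O)C=C(C)C)c1coc(-c2cc(O[Si](C)(C)C(C)(C)C)ccc2O[Si](C)(C)C(C)(C)C)c1 | intermediate
17 | (S)-1-[5-(2,5-dihydroxyphenyl)furan-3-yl]-4-methylpent-3-en-1-yl 3-methylbut-2-enoate | CC(C)=CC[C@H](OC(=O)C=C(C)C)c1coc(-c2cc(O)ccc2O)c1 | target

Total step count: 11
Longest linear sequence: 8 steps (steps 1, 2, 3, 7, 8, 9, 10, 11; the arene branch, steps 4 to 11, is equally long)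

Steps most likely to fail

1. Step 9. The hydroxyl may lose against the oxirane oxygen or the prenyl alkene as nucleophile, the spiro intermediate may not aromatise cleanly, or the furyl carbinol may ionise under the Lewis acid. The fallback uses known chemistry, sets out from 10 and comes back at 14; it gives up the oxirane as leaving group and sets C1' by reagent control.
   - Alkyne 10 is deprotonated again to 9 (n-BuLi, THF, −78 °C) and added to 2,2-dimethyl-1,3-dioxan-5-one to give 5-{[2,5-bis(tert-butyldimethylsilyloxy)phenyl]ethynyl}-2,2-dimethyl-1,3-dioxan-5-ol F1.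
   - Aqueous acetic acid in THF removes the acetonide to give 2-{[2,5-bis(tert-butyldimethylsilyloxy)phenyl]ethynyl}propane-1,2,3-triol F2. Its two hydroxymethyl arms are equivalent, so the established cyclodehydration of 3-alkyne-1,2-diols (Ph3PAuCl/AgOTf, THF, 0 °C) can give only {5-[2,5-bis(tert-butyldimethylsilyloxy)phenyl]furan-3-yl}methanol F3.
   - MnO2 oxidises this to 5-[2,5-bis(tert-butyldimethylsilyloxy)phenyl]furan-3-carbaldehyde F4.
   - Brown allylation with the B-allyldiisopinocampheylborane made from (+)-α-pinene (Si-face addition to aryl aldehydes) should give (S)-1-{5-[2,5-bis(tert-butyldimethylsilyloxy)phenyl]furan-3-yl}but-3-en-1-ol F5.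
   - Cross-metathesis with 2-methylbut-2-ene (second-generation Grubbs catalyst) turns the allyl into the prenyl group and gives 14.

2. Step 8. Oxygen transfer to the electron-poor alkene flanked by the alkyne may be slow, facial selectivity may erode, or the tertiary propargylic oxirane may be opened by isopropoxide. The fallback sets out from 11 and comes back at 14; the centre is set by reduction instead of epoxidation.
   - Hydroxyl-directed epoxidation with VO(acac)2 and t-BuOOH gives the racemic trans-epoxy alcohol F6.
   - The gold conditions of step 9 convert it, by way of the racemic spiro-epoxy dihydrofuran F7, into the racemic furyl carbinol F8.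
   - Dess–Martin periodinane buffered with NaHCO3 gives 1-{5-[2,5-bis(tert-butyldimethylsilyloxy)phenyl]furan-3-yl}-4-methylpent-3-en-1-one F9.
   - Corey–Bakshi–Shibata reduction with the (R)-methyl oxazaborolidine and catecholborane in toluene at −78 °C, the furyl group acting as the large substituent, should give 14 without touching the prenyl alkene. Base is avoided throughout so that the β,γ-enone does not move into conjugation.

3. Step 2. Tin may be delivered to the distal alkyne carbon, the addition may not be cleanly anti, or the diene may slow the catalyst. The fallback sets out from 3 and comes back at 5.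
   - A tin-free anti-hydroalumination with LiAlH4 and a small amount of AlCl3 in THF is used. This is the classical modification that places aluminium on the alkyne carbon next to the carbinol.
   - Iodinolysis of the vinylalane with I2 at −78 °C would give 5 directly and replace steps 2 and 3; no new isolable compound is made.

Further compounds
F1 | step 9 | 5-{[2,5-bis(tert-butyldimethylsilyloxy)phenyl]ethynyl}-2,2-dimethyl-1,3-dioxan-5-ol | CC1(C)OCC(O)(C#Cc2cc(O[Si](C)(C)C(C)(C)C)ccc2O[Si](C)(C)C(C)(C)C)CO1
F2 | step 9 | 2-{[2,5-bis(tert-butyldimethylsilyloxy)phenyl]ethynyl}propane-1,2,3-triol | OCC(O)(CO)C#Cc1cc(O[Si](C)(C)C(C)(C)C)ccc1O[Si](C)(C)C(C)(C)C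
F3 | step 9 | {5-[2,5-bis(tert-butyldimethylsilyloxy)phenyl]furan-3-yl}methanol | OCc1coc(-c2cc(O[Si](C)(C)C(C)(C)C)ccc2O[Si](C)(C)C(C)(C)C)c1
F4 | step 9 | 5-[2,5-bis(tert-butyldimethylsilyloxy)phenyl]furan-3-carbaldehyde | O=Cc1coc(-c2cc(O[Si](C)(C)C(C)(C)C)ccc2O[Si](C)(C)C(C)(C)C)c1
F5 | step 9 | (S)-1-{5-[2,5-bis(tert-butyldimethylsilyloxy)phenyl]furan-3-yl}but-3-en-1-ol | C=CC[C@H](O)c1coc(-c2cc(O[Si](C)(C)C(C)(C)C)ccc2O[Si](C)(C)C(C)(C)C)c1
F6 | step 8 | racemic (2S*,3S*)-{2-{[2,5-bis(tert-butyldimethylsilyloxy)phenyl]ethynyl}-3-(3-methylbut-2-enyl)oxiran-2-yl}methanol (racemate, one enantiomer drawn) | OC[C@]1(C#Cc2cc(O[Si](C)(C)C(C)(C)C)ccc2O[Si](C)(C)C(C)(C)C)O[C@H]1CC=C(C)C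
F7 | step 8 | racemic (2S*,3S*)-6-[2,5-bis(tert-butyldimethylsilyloxy)phenyl]-2-(3-methylbut-2-enyl)-1,5-dioxaspiro[2.4]hept-6-ene (racemate, one enantiomer drawn, not isolated) | O1C[C@]2(C=C1c3cc(O[Si](C)(C)C(C)(C)C)ccc3O[Si](C)(C)C(C)(C)C)O[C@H]2CC=C(C)C
F8 | step 8 | racemic 1-{5-[2,5-bis(tert-butyldimethylsilyloxy)phenyl]furan-3-yl}-4-methylpent-3-en-1-ol | CC(C)=CCC(O)c1coc(-c2cc(O[Si](C)(C)C(C)(C)C)ccc2O[Si](C)(C)C(C)(C)C)c1
F9 | step 8 | 1-{5-[2,5-bis(tert-butyldimethylsilyloxy)phenyl]furan-3-yl}-4-methylpent-3-en-1-one | CC(C)=CCC(=O)c1coc(-c2cc(O[Si](C)(C)C(C)(C)C)ccc2O[Si](C)(C)C(C)(C)C)c1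
F0 | step 2 | none | none
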